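## Retrosynthetic overview
1. The target comes from its 7-allyl isomer by a final E-selective allyl → propenyl shift. With an unconjugated side chain, the catechol-derived half cannot enter 8–8′ or 8–5′ coupling.
2. Both C–O bonds of the dioxane ring are opened at once, giving (E)-4-propenylsyringol and 5-allyl-3-methoxy-1,2-benzoquinone. They are joined by a redox-neutral 8-O-4′ coupling under chiral phosphoric acid control, followed by p-quinone methide closure (7-O-3′).
3. Both partners come from one monomer, 4-allyl-2,6-dimethoxyphenol. One portion is isomerised and the other is oxidatively demethylated.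
4. Ring order: both arenes are bought. Only the 1,4-dioxane ring is built, C8–O first (sets 8R) and C7–O second (sets 7R, trans).

Assumption: no precedent fixes the sense of induction in step 3, so the route is written for the enantiomer of TRIP that delivers the (2R,3R) series; chiral HPLC and CD of the first run show which one this is, and both are equally available.

## Route

Step 1
Reactants: 1 4-allyl-2,6-dimethoxyphenol (methoxyeugenol)
Product: 2 (E)-2,6-dimethoxy-4-(prop-1-enyl)phenol ((E)-4-propenylsyringol)
Conditions: RuClH(CO)(PPh3)3 (1 mol %), toluene, 80 °C, 3 h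
Reagents that add atoms: none
Why: Metal-hydride alkene isomerisation (Ru–H insertion/β-hydride elimination) moves the double bond into conjugation with the arene and settles on the thermodynamic E isomer (E:Z ≥ 95:5), and free eugenol-type phenols are tolerated.

Step 2
Reactants: 1 4-allyl-2,6-dimethoxyphenol (second portion)
Product: 3 5-allyl-3-methoxy-1,2-benzoquinone
Conditions: IBX (1.1 equiv), THF, 0 °C → rt, dark, 3 h; filter, cold aq NaHCO3 wash, concentrate below 20 °C, use the same day
Reagents that add atoms: 2-iodoxybenzoic acid (IBX), O=C1OI(=O)(O)c2ccccc12 (delivers the new carbonyl oxygen)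
Why: In this IBX oxidative demethylation of a 2-methoxyphenol, the phenol binds to I(V), oxygen passes to a methoxy-bearing ortho carbon and methanol is lost; the two ortho positions are equivalent, so only one quinone can form, and the isolated allyl group is inert at rt.

Step 3
Reactants: 2 (E)-4-propenylsyringol (1.3 equiv); 3 5-allyl-3-methoxy-1,2-benzoquinone (1.0 equiv)
Product: 5 (2R,3R)-7-allyl-2-(4-hydroxy-3,5-dimethoxyphenyl)-5-methoxy-3-methyl-2,3-dihydro-1,4-benzodioxine, via (8R)-p-quinone methide 4 (not isolated)
Conditions: TRIP (10 mol %) of the handedness that gives (2R,3R)-5, 4 Å MS, toluene–CH2Cl2 4:1, −40 °C, 3 added over 4 h, Ar, dark, 24 h; then rt, 2 h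
Reagents that add atoms: none
Why: Proposed new method: this is a redox-neutral, fully atom-economic formal [4+2] (inverse-demand hetero-Diels–Alder type) of an o-quinone with a p-hydroxystyrene under chiral phosphoric acid control; the P–OH hydrogen-bonds to the more basic C1 carbonyl of 3 (vinylogous ester with the 3-OMe), which makes the oxygen on C2 the electrophilic terminus (or the spin-bearing one after proton-coupled electron transfer from 2), while P=O holds the phenol OH of 2 and raises the nucleophilicity of C8; the ring carbons of 3 with large LUMO or spin coefficients (C3, C5) are substituted, so oxygen is the accessible site, as it is for syringyl units and for o-chloranil; C8 bonds through its Re face to that oxygen inside the chiral pocket, irreversibly because the quinone aromatises, and this sets 8R; the freed ortho-phenol then adds to C7 of 4 (6-exo-trig oxa-Michael addition), and because this closure is reversible under the acid, C7 settles as the trans-diequatorial 7R centre; the closest known reaction types are the racemic Ag2O-mediated catechol/propenylphenol benzodioxane coupling with the same connectivity, the enantioselective organocatalytic [4+2] and α-aryloxylation of enamines and ketene enolates at the oxygen of o-quinones, and phosphoric-acid-catalysed formal cycloadditions of hydroxystyrenes with quinone-type acceptors through remote OH activation.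

Step 4
Reactants: 5 (2R,3R)-7-allyl-2-(4-hydroxy-3,5-dimethoxyphenyl)-5-methoxy-3-methyl-2,3-dihydro-1,4-benzodioxine
Product: 6 (2R,3R)-2-(4-hydroxy-3,5-dimethoxyphenyl)-5-methoxy-3-methyl-7-[(E)-prop-1-enyl]-2,3-dihydro-1,4-benzodioxine (target)
Conditions: RuClH(CO)(PPh3)3 (2 mol %), toluene, 70 °C, 4 h; recrystallise
Reagents that add atoms: none
Why: The same neutral metal-hydride alkene isomerisation gives the conjugated E-propenyl group; neither stereocentre takes part, C8 has no epimerisation pathway, and any reversible opening at C7 returns to the trans isomer.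

## Compound list
1 | 4-allyl-2,6-dimethoxyphenol (methoxyeugenol) | C=CCc1cc(OC)c(O)c(OC)c1 | starting material
2 | (E)-2,6-dimethoxy-4-(prop-1-enyl)phenol | C/C=C/c1cc(OC)c(O)c(OC)c1 | intermediate
3 | 5-allyl-3-methoxy-1,2-benzoquinone (3-methoxy-5-(prop-2-enyl)cyclohexa-3,5-diene-1,2-dione) | C=CCC1=CC(=O)C(=O)C(OC)=C1 | intermediate
4 | 4-[(2R)-2-(4-allyl-2-hydroxy-6-methoxyphenoxy)propylidene]-2,6-dimethoxycyclohexa-2,5-dien-1-one | C[C@H](C=C1C=C(OC)C(=O)C(OC)=C1)Oc1c(O)cc(CC=C)cc1OC | intermediate (not isolated)
5 | (2R,3R)-7-allyl-2-(4-hydroxy-3,5-dimethoxyphenyl)-5-methoxy-3-methyl-2,3-dihydro-1,4-benzodioxine | C=CCc1cc(OC)c2c(c1)O[C@H](c1cc(OC)c(O)c(OC)c1)[C@@H](C)O2 | intermediate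
6 | (2R,3R)-2-(4-hydroxy-3,5-dimethoxyphenyl)-5-methoxy-3-methyl-7-[(E)-prop-1-enyl]-2,3-dihydro-1,4-benzodioxine | C/C=C/c1cc(OC)c2c(c1)O[C@H](c1cc(OC)c(O)c(OC)c1)[C@@H](C)O2 | target

## Step count and risks
Total steps: 4. Longest linear sequence: 3 (1 → 2 or 3 → 5 → 6).

**Most likely to fail, first: step 3.**
- The risks are a racemic background reaction (uncatalysed or radical-chain coupling), acid dimerisation of 2, tautomerisation of 3 to a vinyl quinone methide, and C-attack at C6 of 3.
- The fallback sets out from 2 and 3 and comes back at 5. It gives up catalyst control and relies on resolution.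
- 2 and 3 are stirred over Ag2O in benzene–acetone at rt in the dark. The classical silver-oxide catechol/propenylphenol coupling contains this same mixture once its catechol has been oxidised.
- The free phenoxyl radical of 2 couples through C8 to the oxygen on C2 of 3. This gives 4 together with its mirror image, the (8S)-p-quinone methide F1.
- Both close under a trace of TsOH to the trans ring, giving 5 and the (2S,3S)-enantiomer F2 as a racemate.
- Preparative SFC on an immobilised amylose phase separates them, and 5 goes on to step 4.

**Second: step 2.**
- The risks are dimerisation or tautomerisation of 3 during its formation and over-oxidation.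
- The fallback sets out from 1 and comes back at 3. It separates ether cleavage from oxidation.
- Chelation-controlled, redox-neutral mono-demethylation uses AlCl3 (1.1 equiv) and pyridine in refluxing CH2Cl2. It gives 5-allyl-3-methoxybenzene-1,2-diol F3, and the aluminium catecholate stops a second cleavage.
- F3 can be stored. It is dehydrogenated just before use with Ag2O/Na2SO4 in dry Et2O at 0 °C for 10 min.
- Filtration and a solvent swap to toluene give a dry solution of 3.

**Third: step 4.**
- The risks are catalyst inhibition by the free syringyl phenol, quinone methide chemistry at C7 on heating, and residual Z isomer.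
- The fallback sets out from 5 and comes back at 6. It masks the phenol so that no quinone methide can form.
- Ac2O/pyridine gives the aryl acetate of 5, F4.
- PdCl2(MeCN)2 in CH2Cl2 at rt isomerises the allyl group to give the aryl acetate of 6, F5, which is recrystallised to remove the Z isomer.
- Brief aminolysis with pyrrolidine in CH2Cl2 at 0 °C releases 6.

## Further compounds
F1 | step 3 | 4-[(2S)-2-(4-allyl-2-hydroxy-6-methoxyphenoxy)propylidene]-2,6-dimethoxycyclohexa-2,5-dien-1-one (enantiomer of 4) | C[C@@H](C=C1C=C(OC)C(=O)C(OC)=C1)Oc1c(O)cc(CC=C)cc1OC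
F2 | step 3 | (2S,3S)-7-allyl-2-(4-hydroxy-3,5-dimethoxyphenyl)-5-methoxy-3-methyl-2,3-dihydro-1,4-benzodioxine (enantiomer of 5) | C=CCc1cc(OC)c2c(c1)O[C@@H](c1cc(OC)c(O)c(OC)c1)[C@H](C)O2
F3 | step 2 | 5-allyl-3-methoxybenzene-1,2-diol | C=CCc1cc(O)c(O)c(OC)c1
F4 | step 4 | 4-[(2R,3R)-7-allyl-5-methoxy-3-methyl-2,3-dihydro-1,4-benzodioxin-2-yl]-2,6-dimethoxyphenyl acetate | C=CCc1cc(OC)c2c(c1)O[C@H](c1cc(OC)c(OC(C)=O)c(OC)c1)[C@@H](C)O2
F5 | step 4 | 4-[(2R,3R)-5-methoxy-3-methyl-7-[(E)-prop-1-enyl]-2,3-dihydro-1,4-benzodioxin-2-yl]-2,6-dimethoxyphenyl acetate | C/C=C/c1cc(OC)c2c(c1)O[C@H](c1cc(OC)c(OC(C)=O)c(OC)c1)[C@@H](C)O2
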